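**Strategy.** Everything rests on cutting one 2-butanoyl-4,4-dimethylcyclohexane-1,3,5-trione (filicinic) ring at two Claisen bonds, C3–C4 and C1–C2 (C1 butanoyl-bearing, C3 bridge-bearing, C5 = CMe2). In one operation the enolate of an aryl lactone (a dihydrocoumarin fused to the central phloroglucinol ring) is acylated by the enol lactone 3,3-dimethyl-6-propylpyran-2,4-dione, and the β-diketone carbon so released closes the carbocycle onto the aryl ester, as in polyketide Claisen cyclisation. The step exploits the β-triketone pattern C2/C4/C6 of this ring, its non-enolisable C5Me2 and the phenolic OH ortho to the CH2 bridge, used as ester tether and leaving group. It is the only ring closure of the skeleton; the other filicinic ring, from dearomatising methylation, is attached last through a methylene bridge.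

Key step: step 4

Remark: the target has no stereocentre and is achiral, so no step has to set or preserve configuration.
Remark: pentan-2-one, dimethylmalonyl dichloride, 1-(2,4,6-trihydroxyphenyl)butan-1-one and acrylic acid are taken as commercially available.
Remark: lactone 7 is written as the 6-butanoyl regioisomer; the 8-butanoyl isomer would converge on the same compound 9 in step 4, because the lactone oxygen is set free there as a phenol.
Remark: enolates, phenoxides and ammonium salts are treated as salt forms of the numbered compounds; in the ring built in step 4, C1 carries the butanoyl group, C2 an OH, C3 the CH2 bridge, C4 an OH, C5 the two methyls and C6 the ring C=O.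

Step 1
Reactants: 1 pentan-2-one
Product: 2 2-(trimethylsilyloxy)pent-1-ene
Conditions: LDA (commercial solution, 1.05 equiv), THF, −78 °C; TMSCl, −78 °C → rt
Reagents that add atoms: chlorotrimethylsilane, C[Si](C)(C)Cl
Why: Kinetic deprotonation of the methyl ketone at the less hindered CH3 by LDA at −78 °C and O-silylation should give the terminal silyl enol ether (kinetic silyl enol ether formation).

Step 2
Reactants: 2 2-(trimethylsilyloxy)pent-1-ene; 3 dimethylmalonyl dichloride
Product: 4 3,3-dimethyl-6-propyl-2H-pyran-2,4(3H)-dione
Conditions: Et2O, −78 °C → rt (2 added slowly to 3)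
Reagents that add atoms: none
Why: Effenberger-type pyranone synthesis, in which the terminal enol-ether carbon is C-acylated by one acid chloride and the enol oxygen of the resulting β-diketone closes onto the second one, while the CMe2 group keeps the product as the non-aromatic enol lactone.

Step 3
Reactants: 5 1-(2,4,6-trihydroxyphenyl)butan-1-one; 6 acrylic acid
Product: 7 6-butanoyl-5,7-dihydroxychroman-2-one
Conditions: acrylic acid (1.0 equiv), Amberlyst-15, toluene–dioxane, 100 °C
Reagents that add atoms: none
Why: Brønsted-acid-catalysed Friedel–Crafts conjugate addition of the electron-rich ring to acrylic acid followed by lactonisation with an ortho-OH is the standard entry to 3,4-dihydrocoumarins, and the acyloxy group formed should deactivate the ring against a second annulation.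

Step 4
Reactants: 7 6-butanoyl-5,7-dihydroxychroman-2-one; 4 3,3-dimethyl-6-propyl-2H-pyran-2,4(3H)-dione
Product: 9 norflavaspidic acid BB, via acyl lactone 8 (not isolated)
Conditions: LiHMDS (3.1 equiv), THF–DMPU, −78 °C; then 4 (1.2 equiv), −78 → 0 °C; 1 M HCl
Reagents that add atoms: none
Why: Proposed new method: the lithium enolate at C3 of the aryl lactone (the butanoyl ketone is not enolised because the two flanking phenoxides make it a vinylogous carboxylate) attacks the enol-lactone carbonyl of 4 in a crossed Claisen condensation (C3–C4 bond), which opens the pyrandione and unmasks in 8 the β-diketone enolate C1 that was hidden as the ring enol ether. C1 then attacks the aryl-lactone carbonyl C2 intramolecularly (Dieckmann-type Claisen, C1–C2 bond) and the tetrahedral intermediate expels the phenoxide, so the lactone oxygen becomes the free ortho-OH of the aromatic ring and the former pyran oxygen the butanoyl C=O. The closest known reactions are the acyl transfer from enol lactones of the diketene type to enolates, the methoxide-induced rearrangement of 3,3-dimethylpyran-2,4-diones to 4,4-dimethylcyclohexane-1,3,5-triones and the Claisen cyclisation of 3,5,7-triketo esters to acylphloroglucinols. The carbocycle closes in a 6-(enolexo)-exo-trig mode and no stereocentre is formed. The step needs regioselective C-cyclisation: C5Me2 cannot enolise, C1 is the only carbon that reaches C2 through a six-membered transition state (the butanoyl α-CH2 would give an eight-membered ring), and O-acylation is reversible whereas C-acylation ends in the stabilised β-triketone anion. It also needs attack of the enolate on the lactone carbonyl of 4 and not proton transfer or conjugate addition, which the hard lithium enolate at −78 °C and the vinylogous-anhydride activation of that carbonyl should secure.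

Step 5
Reactants: 5 1-(2,4,6-trihydroxyphenyl)butan-1-one
Product: 10 butyrylfilicinic acid
Conditions: NaOMe, MeI (2.2 equiv), MeOH, 0 °C → rt
Reagents that add atoms: iodomethane, CI
Why: Known dearomatising gem-dimethylation of acylphloroglucinols, in which the first C-methyl group makes the same ring carbon the most nucleophilic one, so that the second methyl should enter there and lock the ring as the β-triketone.

Step 6
Reactants: 10 butyrylfilicinic acid; 9 norflavaspidic acid BB
Product: 13 filixic acid BBB, via Mannich base 11 (not isolated), via methylene trione 12 (not isolated)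
Conditions: Me2N=CH2+ I− (1.0 equiv), MeCN, rt; then 9, 50 °C
Reagents that add atoms: N,N-dimethylmethyleneiminium iodide (Eschenmoser's salt), C[N+](C)=C.[I-]
Why: Mannich reaction at the single nucleophilic ring CH of 10, thermal loss of dimethylamine to the methylene trione 12 and Friedel–Crafts-type Michael addition of the only free aromatic CH of 9 (the known Mannich/Knoevenagel–Michael methylene bridging of acylphloroglucinols) should give the unsymmetrical union without free formaldehyde, which suppresses homodimers.

**Compound list**

1 | pentan-2-one | CCCC(C)=O | starting material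
2 | 2-(trimethylsilyloxy)pent-1-ene | CCCC(=C)O[Si](C)(C)C | intermediate
3 | dimethylmalonyl dichloride (2,2-dimethylpropanedioyl dichloride) | CC(C)(C(=O)Cl)C(=O)Cl | starting material
4 | 3,3-dimethyl-6-propyl-2H-pyran-2,4(3H)-dione | CCCC1=CC(=O)C(C)(C)C(=O)O1 | intermediate
5 | 1-(2,4,6-trihydroxyphenyl)butan-1-one (butyrylphloroglucinol) | CCCC(=O)c1c(O)cc(O)cc1O | starting material
6 | acrylic acid | C=CC(=O)O | starting material
7 | 6-butanoyl-5,7-dihydroxychroman-2-one (6-butanoyl-5,7-dihydroxy-3,4-dihydro-2H-chromen-2-one) | CCCC(=O)c1c(O)cc2OC(=O)CCc2c1O | intermediate
8 | 6-butanoyl-3-(2,2-dimethyl-3,5-dioxooctanoyl)-5,7-dihydroxychroman-2-one (acyl lactone, not isolated) | CCCC(=O)CC(=O)C(C)(C)C(=O)C1Cc2c(O)c(C(=O)CCC)c(O)cc2OC1=O | intermediate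
9 | norflavaspidic acid BB: 2-butanoyl-4-[(3-butanoyl-2,4,6-trihydroxyphenyl)methyl]-3,5-dihydroxy-6,6-dimethylcyclohexa-2,4-dien-1-one | CCCC(=O)C1=C(O)C(Cc2c(O)cc(O)c(C(=O)CCC)c2O)=C(O)C(C)(C)C1=O | intermediate
10 | butyrylfilicinic acid: 2-butanoyl-3,5-dihydroxy-6,6-dimethylcyclohexa-2,4-dien-1-one | CCCC(=O)C1=C(O)C=C(O)C(C)(C)C1=O | intermediate
11 | Mannich base: 2-butanoyl-4-(dimethylaminomethyl)-3,5-dihydroxy-6,6-dimethylcyclohexa-2,4-dien-1-one (not isolated) | CCCC(=O)C1=C(O)C(CN(C)C)=C(O)C(C)(C)C1=O | intermediate
12 | methylene trione: 2-butanoyl-3-hydroxy-6,6-dimethyl-4-methylidenecyclohex-2-ene-1,5-dione (not isolated) | CCCC(=O)C1=C(O)C(=C)C(=O)C(C)(C)C1=O | intermediate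
13 | filixic acid BBB (CNP0086314.0): 4,4'-[(5-butanoyl-2,4,6-trihydroxy-1,3-phenylene)bis(methylene)]bis(2-butanoyl-3,5-dihydroxy-6,6-dimethylcyclohexa-2,4-dien-1-one), achiral | CCCC(=O)C1=C(O)C(Cc2c(O)c(CC3=C(O)C(C)(C)C(=O)C(C(=O)CCC)=C3O)c(O)c(C(=O)CCC)c2O)=C(O)C(C)(C)C1=O | target

**Totals.** Total step count: 6. Longest linear sequence: 4 steps (1, 2, 4, 6).

**Steps most likely to fail**

Step 4 (Proposed new method). The trilithio species of 7 may be poorly soluble. The lactone enolate may take a proton from the propyl α-CH2 or the ring CH of 4 instead of adding to it, or add in a conjugate sense at the propyl-bearing enol carbon. The 2,2-dimethyl-1,3-dicarbonyl unit of 8 may suffer retro-Claisen cleavage by phenoxide before the ring closes. The fallback uses known chemistry, sets out from 10 and 5 and comes back to the route at 9. Compound 10 is converted with Eschenmoser's salt into Mannich base 11 as in step 6 and warmed with an excess of 5 (MeCN, 50 °C), so that methylene trione 12 is captured by one of the two equivalent free ring positions of 5 to give 9. This is the classical methylene bridging of an acylfilicinic acid with an acylphloroglucinol, and the excess of 5 suppresses double bridging. In this case the filicinic ring stems from the dearomatising methylation of step 5 and no ring is closed at this stage. The fallback makes no compound outside the list (F0).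

Step 3. The acyl-deactivated ring may react sluggishly, acrylic acid may polymerise, a second annulation may follow the first, or Friedel–Crafts acylation may divert material to a chroman-4-one. The fallback sets out from 5 and comes back at 7. Compound 5, Meldrum's acid and paraformaldehyde (cat. proline, MeCN, rt) should give, by Knoevenagel condensation and Friedel–Crafts Michael addition, 5-[(3-butanoyl-2,4,6-trihydroxyphenyl)methyl]-2,2-dimethyl-1,3-dioxane-4,6-dione F1. Heating (pyridine–toluene, 100 °C) lets an ortho-OH open the dioxanedione with loss of acetone to 6-butanoyl-5,7-dihydroxy-2-oxochromane-3-carboxylic acid F2, which decarboxylates under the same conditions to 7.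

Step 6. Methylene trione 12 may be intercepted by unreacted 10 to give the symmetrical methylene-bis compound, may oligomerise, or the methylene bridges may scramble by retro-Michael exchange on prolonged warming. The fallback reverses the polarity of the bridge-forming step; it sets out from 9 and comes back at 13. Compound 9 is aminomethylated with Eschenmoser's salt (MeCN, rt) at its only free aromatic CH to give the aryl Mannich base 2-butanoyl-4-{[3-butanoyl-5-(dimethylaminomethyl)-2,4,6-trihydroxyphenyl]methyl}-3,5-dihydroxy-6,6-dimethylcyclohexa-2,4-dien-1-one F3. On warming with 10 (MeCN, 50 °C) this should lose dimethylamine to an ortho-quinone methide, which is trapped by the nucleophilic ring carbon of 10 to give 13.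

**Further compounds**

F0 | step 4 | none | none
F1 | step 3 | 5-[(3-butanoyl-2,4,6-trihydroxyphenyl)methyl]-2,2-dimethyl-1,3-dioxane-4,6-dione | CCCC(=O)c1c(O)cc(O)c(CC2C(=O)OC(C)(C)OC2=O)c1O
F2 | step 3 | 6-butanoyl-5,7-dihydroxy-2-oxochromane-3-carboxylic acid | CCCC(=O)c1c(O)cc2OC(=O)C(C(=O)O)Cc2c1O
F3 | step 6 | 2-butanoyl-4-{[3-butanoyl-5-(dimethylaminomethyl)-2,4,6-trihydroxyphenyl]methyl}-3,5-dihydroxy-6,6-dimethylcyclohexa-2,4-dien-1-one | CCCC(=O)C1=C(O)C(Cc2c(O)c(CN(C)C)c(O)c(C(=O)CCC)c2O)=C(O)C(C)(C)C1=O
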